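The dihydropyranone ring (ring C) of the flavanone unit is disconnected at C3–C2 and at O1–C8a, so that C2 and O1 arrive together as the carbonyl group of 4-(benzyloxy)benzaldehyde. The key step exploits the C4 ketone, which sits on ring A ortho to C8a: as its silyl enol ether it delivers C3 in a catalytic enantioselective Mukaiyama aldol addition that sets C2 as R, and as an ortho acyl group it activates a C8a–F bond for SNAr by the aldolate oxygen, released by fluoride in the same flask. The precursor is a 6-fluoro-2,4-bis(benzyloxy)acetophenone that already carries the flavone at ring carbon 3, assembled by Negishi coupling.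

Key step: step 7

Remark on numbering: flavanone numbering (O1, C2, C3, C4, C4a, C5 to C8, C8a) is used for the ring formed in step 7; the target stereocenter is (2R).
Assumption: the (R,R)-bisphosphoramide (two (R)-N,N'-dimethyl-1,1'-binaphthyl-2,2'-diamine phosphoramide units joined by an N,N'-dimethylpentane-1,5-diamine linker) directs the enol ether to the Re face of the aryl aldehyde, which gives the (R)-aldolate; if the sense is opposite on this substrate, the (S,S)-antipode is used without other change.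

Step 1
Reactants: 1 5-fluorobenzene-1,3-diol
Product: 2 1-(2-fluoro-4,6-dihydroxyphenyl)ethan-1-one
Conditions: AcOH, BF3·OEt2 (Lewis acid promoter), 90 °C; aq. NaOAc work-up
Reagents that add atoms: acetic acid, CC(=O)O
Why: Friedel–Crafts (Nencki-type) C-acylation of the resorcinol should occur at C4, ortho to one hydroxyl and para to the other, and not at the doubly flanked C2, and C4 and C6 are equivalent so a single ketone is expected.

Step 2
Reactants: 2 1-(2-fluoro-4,6-dihydroxyphenyl)ethan-1-one
Product: 3 1-(6-fluoro-2,4-dihydroxy-3-iodophenyl)ethan-1-one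
Conditions: I2 (0.4 equiv), HIO3 (0.2 equiv), EtOH/H2O, 25 to 40 °C
Reagents that add atoms: iodine, II; iodic acid, O[I](=O)=O
Why: Electrophilic aromatic iodination should go to the carbon flanked by both hydroxyls, as it does in 2,4-dihydroxyacetophenone, because the only other free position is deactivated by the adjacent fluorine.

Step 3
Reactants: 3 1-(6-fluoro-2,4-dihydroxy-3-iodophenyl)ethan-1-one
Product: 4 1-[2,4-bis(benzyloxy)-6-fluoro-3-iodophenyl]ethan-1-one
Conditions: BnBr (2.4 equiv), K2CO3, DMF, 60 °C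
Reagents that add atoms: benzyl bromide, BrCc1ccccc1
Why: Williamson ether synthesis (SN2 on benzyl bromide) should alkylate both phenoxides, the chelated and hindered ortho hydroxyl needing the dipolar solvent and warming.

Step 4
Reactants: 5 5-hydroxy-7-methoxy-2-(4-methoxyphenyl)-4H-chromen-4-one (apigenin 7,4'-dimethyl ether, a catalog natural product)
Product: 6 5-(benzyloxy)-7-methoxy-2-(4-methoxyphenyl)-4H-chromen-4-one
Conditions: BnBr, K2CO3, DMF, 80 °C
Reagents that add atoms: benzyl bromide, BrCc1ccccc1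
Why: Williamson ether synthesis on the chelated 5-hydroxyl, which is the only acidic site, should proceed under forcing carbonate conditions.

Step 5
Reactants: 6 5-(benzyloxy)-7-methoxy-2-(4-methoxyphenyl)-4H-chromen-4-one; 4 1-[2,4-bis(benzyloxy)-6-fluoro-3-iodophenyl]ethan-1-one
Product: 9 3-[3-acetyl-2,6-bis(benzyloxy)-4-fluorophenyl]-5-(benzyloxy)-7-methoxy-2-(4-methoxyphenyl)-4H-chromen-4-one, via 3-lithioflavone 7 (not isolated), via flavon-3-ylzinc chloride 8 (not isolated)
Conditions: LiN(i-Pr)2, THF, −78 °C; ZnCl2, −78 to 25 °C; then 4, Pd2(dba)3 (2.5 mol %), RuPhos (10 mol %), THF, 65 °C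
Reagents that add atoms: none
Why: Carbonyl-directed deprotonation of the flavone at C3, transmetalation to zinc and Negishi cross-coupling with a bulky dialkylbiarylphosphine ligand suited to tetra-ortho-substituted biaryls should join the two rings, the arylzinc tolerating the methyl ketone of 4.

Step 6
Reactants: 9 3-[3-acetyl-2,6-bis(benzyloxy)-4-fluorophenyl]-5-(benzyloxy)-7-methoxy-2-(4-methoxyphenyl)-4H-chromen-4-one
Product: 10 3-{2,6-bis(benzyloxy)-4-fluoro-3-[1-(trimethylsilyloxy)ethenyl]phenyl}-5-(benzyloxy)-7-methoxy-2-(4-methoxyphenyl)-4H-chromen-4-one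
Conditions: LiN(SiMe3)2, THF, −78 °C; Me3SiCl, −78 to 0 °C; non-aqueous work-up, used crude
Reagents that add atoms: chlorotrimethylsilane, C[Si](C)(C)Cl
Why: Enolate formation at the methyl ketone, the only enolizable position, followed by O-silylation is a standard silyl enol ether preparation and should leave the non-enolizable flavone carbonyl alone.

Step 7
Reactants: 10 3-{2,6-bis(benzyloxy)-4-fluoro-3-[1-(trimethylsilyloxy)ethenyl]phenyl}-5-(benzyloxy)-7-methoxy-2-(4-methoxyphenyl)-4H-chromen-4-one; 11 4-(benzyloxy)benzaldehyde (1.5 equiv)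
Product: 14 (2R)-5,7-bis(benzyloxy)-2-[4-(benzyloxy)phenyl]-6-[5-(benzyloxy)-7-methoxy-2-(4-methoxyphenyl)-4-oxo-4H-chromen-3-yl]-2,3-dihydro-4H-chromen-4-one, via trichlorosilyl aldolate 12 (not isolated), via cesium aldolate 13 (not isolated)
Conditions: SiCl4 (2 equiv), (R,R)-bisphosphoramide (5 mol %), i-Pr2NEt (20 mol %), CH2Cl2, −78 °C; volatiles off in vacuo; CsF (8 equiv), DMF, 0 to 25 °C (same flask)
Reagents that add atoms: none
Why: The bisphosphoramide-bound trichlorosilyl cation formed from SiCl4 activates aldehyde 11, and the terminal enol carbon of 10 (C3) adds to its carbonyl carbon through an open transition state to form C3–C2 and trichlorosilyl aldolate 12 with loss of Me3SiCl; fluoride then strips the silicon to give alkoxide 13, whose oxygen (the former aldehyde oxygen) attacks C8a ortho to the C4 ketone, and the Meisenheimer adduct expels fluoride to form O1–C8a. The closest known reaction types are the Lewis-base-activated SiCl4 Mukaiyama aldol addition of methyl ketone trimethylsilyl enol ethers to aromatic aldehydes and the intramolecular SNAr of an alkoxide on an ortho-acyl aryl fluoride; together they are the stepwise counterpart of a Danishefsky-type hetero-Diels–Alder reaction with fluoride as the leaving group. Ring C of the flavanone closes by a 6-exo-trig addition–elimination at C8a. C2 is the only new stereocenter and is set in the aldol event under catalyst control (Re-face attack on the aldehyde gives R), while the ring closure breaks no bond at C2 and should carry the configuration into 14. The step needs enantiofacial selectivity, secured by the chiral catalyst at −78 °C, and it needs ring closure to outrun retro-aldol cleavage and E1cB loss of the oxygen, which is favoured by releasing the alkoxide only at low temperature in a dipolar aprotic solvent next to an activated C–F bond. Regioselectivity should follow because fluoride is the only good leaving group ortho to the ketone and both benzyloxy groups are meta to C8a, so they do not destabilize the Meisenheimer intermediate.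

Step 8
Reactants: 14 (2R)-5,7-bis(benzyloxy)-2-[4-(benzyloxy)phenyl]-6-[5-(benzyloxy)-7-methoxy-2-(4-methoxyphenyl)-4-oxo-4H-chromen-3-yl]-2,3-dihydro-4H-chromen-4-one
Product: 15 (2R)-5,7-dihydroxy-2-(4-hydroxyphenyl)-6-[5-hydroxy-7-methoxy-2-(4-methoxyphenyl)-4-oxo-4H-chromen-3-yl]-2,3-dihydro-4H-chromen-4-one (target)
Conditions: H2 (1 atm), Pd/C (10 %), EtOAc/MeOH, 25 °C
Reagents that add atoms: none
Why: Catalytic hydrogenolysis of the four aryl benzyl ethers under neutral conditions should leave the tetrasubstituted flavone double bond, both ketones, the two methyl ethers and the base-sensitive C2 stereocenter untouched.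

Compound list
1 | 5-fluorobenzene-1,3-diol | Oc1cc(O)cc(F)c1 | starting material
2 | 1-(2-fluoro-4,6-dihydroxyphenyl)ethan-1-one | CC(=O)c1c(O)cc(O)cc1F | intermediate
3 | 1-(6-fluoro-2,4-dihydroxy-3-iodophenyl)ethan-1-one | CC(=O)c1c(O)c(I)c(O)cc1F | intermediate
4 | 1-[2,4-bis(benzyloxy)-6-fluoro-3-iodophenyl]ethan-1-one | CC(=O)c1c(OCc2ccccc2)c(I)c(OCc2ccccc2)cc1F | intermediate
5 | 5-hydroxy-7-methoxy-2-(4-methoxyphenyl)-4H-chromen-4-one | COc1ccc(-c2cc(=O)c3c(O)cc(OC)cc3o2)cc1 | starting material
6 | 5-(benzyloxy)-7-methoxy-2-(4-methoxyphenyl)-4H-chromen-4-one | COc1ccc(-c2cc(=O)c3c(OCc4ccccc4)cc(OC)cc3o2)cc1 | intermediate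
7 | 3-lithio derivative of 6 | COc1ccc(-c2oc3cc(OC)cc(OCc4ccccc4)c3c(=O)c2[Li])cc1 | intermediate (not isolated)
8 | chloro[5-(benzyloxy)-7-methoxy-2-(4-methoxyphenyl)-4-oxo-4H-chromen-3-yl]zinc | COc1ccc(-c2oc3cc(OC)cc(OCc4ccccc4)c3c(=O)c2[Zn]Cl)cc1 | intermediate (not isolated)
9 | 3-[3-acetyl-2,6-bis(benzyloxy)-4-fluorophenyl]-5-(benzyloxy)-7-methoxy-2-(4-methoxyphenyl)-4H-chromen-4-one | COc1ccc(-c2oc3cc(OC)cc(OCc4ccccc4)c3c(=O)c2-c2c(OCc3ccccc3)cc(F)c(C(C)=O)c2OCc2ccccc2)cc1 | intermediate
10 | trimethylsilyl enol ether of 9 | COc1ccc(-c2oc3cc(OC)cc(OCc4ccccc4)c3c(=O)c2-c2c(OCc3ccccc3)cc(F)c(C(=C)O[Si](C)(C)C)c2OCc2ccccc2)cc1 | intermediate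
11 | 4-(benzyloxy)benzaldehyde | O=Cc1ccc(OCc2ccccc2)cc1 | starting material
12 | 3-{2,6-bis(benzyloxy)-4-fluoro-3-[(3R)-3-[4-(benzyloxy)phenyl]-3-(trichlorosilyloxy)propanoyl]phenyl}-5-(benzyloxy)-7-methoxy-2-(4-methoxyphenyl)-4H-chromen-4-one | COc1ccc(-c2oc3cc(OC)cc(OCc4ccccc4)c3c(=O)c2-c2c(OCc3ccccc3)cc(F)c(C(=O)C[C@H](c3ccc(OCc4ccccc4)cc3)O[Si](Cl)(Cl)Cl)c2OCc2ccccc2)cc1 | intermediate (not isolated)
13 | cesium (1R)-alkoxide of the same aldol (silicon removed) | COc1ccc(-c2oc3cc(OC)cc(OCc4ccccc4)c3c(=O)c2-c2c(OCc3ccccc3)cc(F)c(C(=O)C[C@H](c3ccc(OCc4ccccc4)cc3)[O-])c2OCc2ccccc2)cc1.[Cs+] | intermediate (not isolated)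
14 | (2R)-5,7-bis(benzyloxy)-2-[4-(benzyloxy)phenyl]-6-[5-(benzyloxy)-7-methoxy-2-(4-methoxyphenyl)-4-oxo-4H-chromen-3-yl]-2,3-dihydro-4H-chromen-4-one | COc1ccc(-c2oc3cc(OC)cc(OCc4ccccc4)c3c(=O)c2-c2c(OCc3ccccc3)cc3c(c2OCc2ccccc2)C(=O)C[C@H](c2ccc(OCc4ccccc4)cc2)O3)cc1 | intermediate
15 | (2R)-5,7-dihydroxy-2-(4-hydroxyphenyl)-6-[5-hydroxy-7-methoxy-2-(4-methoxyphenyl)-4-oxo-4H-chromen-3-yl]-2,3-dihydro-4H-chromen-4-one | COc1ccc(-c2oc3cc(OC)cc(O)c3c(=O)c2-c2c(O)cc3c(c2O)C(=O)C[C@H](c2ccc(O)cc2)O3)cc1 | target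

Total step count: 8. Longest linear sequence: 7 steps (steps 1, 2, 3, 5, 6, 7, 8 from compound 1).

Steps most likely to fail

Step 7. Three processes could defeat it:
- the freed alkoxide may undergo retro-aldol cleavage and re-addition, which erodes enantiopurity;
- E1cB loss of the oxygen to the enone may outrun the SNAr closure;
- the flavone carbonyl may bind the chiral silicon Lewis acid and slow the aldol addition.

The fallback builds the ring as a chromone and sets C2 by asymmetric conjugate arylation. It sets out from 9. Hydroxide displaces the activated fluoride (KOH, DMSO/H2O, 60 °C) to give 3-[3-acetyl-2,6-bis(benzyloxy)-4-hydroxyphenyl]-5-(benzyloxy)-7-methoxy-2-(4-methoxyphenyl)-4H-chromen-4-one F1. Heating with N,N-dimethylformamide dimethyl acetal gives the enaminone F2. Aqueous HCl in CH2Cl2 closes it to the chromone 5,7-bis(benzyloxy)-6-[5-(benzyloxy)-7-methoxy-2-(4-methoxyphenyl)-4-oxo-4H-chromen-3-yl]-4H-chromen-4-one F3. Conjugate addition of 4-(benzyloxy)phenylboronic acid to F3 (Pd(OCOCF3)2, the t-BuPyOx enantiomer that delivers 2R, NH4PF6, H2O, 1,2-dichloroethane, 60 °C) comes back to the route at 14.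

Step 5. Transmetalation and reductive elimination at a tetra-ortho-substituted axis may be slow, and the metalated flavone may be protonated or ring-opened before it couples. The fallback exchanges the roles of the partners, so that the flavone is the electrophile. From 6, the lithio species 7 is quenched with I2 to give 5-(benzyloxy)-3-iodo-7-methoxy-2-(4-methoxyphenyl)-4H-chromen-4-one F4. From 4, Miyaura borylation (bis(pinacolato)diboron, PdCl2(dppf), KOAc, dioxane, 90 °C) gives the pinacol boronate F5. Suzuki–Miyaura coupling of F4 and F5 (Pd(OAc)2, SPhos, K3PO4, toluene/H2O, 100 °C) comes back to the route at 9.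

Step 2. Iodination may partly go to the position next to fluorine or proceed twice. The fallback fixes the regiochemistry by symmetry. It sets out from 1, which is iodinated between the hydroxyls as resorcinol itself is (I2, NaHCO3, H2O, 0 °C) to give 5-fluoro-2-iodobenzene-1,3-diol F6. The two remaining ring positions of F6 are equivalent, so acylation (AcOH, BF3·OEt2, 70 °C) can give only one ketone and comes back to the route at 3.

Further compounds
F1 | step 7 | 3-[3-acetyl-2,6-bis(benzyloxy)-4-hydroxyphenyl]-5-(benzyloxy)-7-methoxy-2-(4-methoxyphenyl)-4H-chromen-4-one | COc1ccc(-c2oc3cc(OC)cc(OCc4ccccc4)c3c(=O)c2-c2c(OCc3ccccc3)cc(O)c(C(C)=O)c2OCc2ccccc2)cc1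
F2 | step 7 | (E)-3-(dimethylamino)prop-2-enoyl analogue of F1 (enaminone) | COc1ccc(-c2oc3cc(OC)cc(OCc4ccccc4)c3c(=O)c2-c2c(OCc3ccccc3)cc(O)c(C(=O)/C=C/N(C)C)c2OCc2ccccc2)cc1
F3 | step 7 | 5,7-bis(benzyloxy)-6-[5-(benzyloxy)-7-methoxy-2-(4-methoxyphenyl)-4-oxo-4H-chromen-3-yl]-4H-chromen-4-one | COc1ccc(-c2oc3cc(OC)cc(OCc4ccccc4)c3c(=O)c2-c2c(OCc3ccccc3)cc3occc(=O)c3c2OCc2ccccc2)cc1
F4 | step 5 | 5-(benzyloxy)-3-iodo-7-methoxy-2-(4-methoxyphenyl)-4H-chromen-4-one | COc1ccc(-c2oc3cc(OC)cc(OCc4ccccc4)c3c(=O)c2I)cc1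
F5 | step 5 | 1-[2,4-bis(benzyloxy)-6-fluoro-3-(4,4,5,5-tetramethyl-1,3,2-dioxaborolan-2-yl)phenyl]ethan-1-one | CC(=O)c1c(OCc2ccccc2)c(B2OC(C)(C)C(C)(C)O2)c(OCc2ccccc2)cc1F
F6 | step 2 | 5-fluoro-2-iodobenzene-1,3-diol | Oc1cc(F)cc(O)c1I
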